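Leave the solid alone.

the same everywhere: starting material 10 mM; initiator 5 mol%
- cedar: solid reagent 0.40 equiv; run made earlier
- maple: solid reagent 0.60 equiv; run made earlier
- flask: solid reagent 0.800 equiv; time 30 min

| run | time / min | target / % | idle adduct / % |
|---|---|---|---|
| cedar | 3.00 | 2 | 3 |
| cedar | 10.0 | 7 | 0 |
| cedar | 15.0 | 9 | 4 |
| cedar | 25.0 | 23 | 3 |
| cedar | 40.0 | 30 | 2 |
| maple | 8.00 | 5 | 0 |
| maple | 15.0 | 13 | 4 |
| maple | 20.0 | 18 | 4 |
| maple | 30.0 | 31 | 9 |
| maple | 40.0 | 42 | 6 |

(readings scatter by 1.5 percentage points)

1. the target and idle adduct together standing at 30 min, as a percentage of the starting material charged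
2. concentration of partner in solution at 30 min, in percent of saturation

- target is meant together with its idle adduct
- solid, in amounts per volume of the solution: solid reagent
- the analysis behind the earlier runs scatters by 1.5 percentage points, standard deviation
- at the start none of the solid reagent is in solution
- partner is what solid reagent becomes in solution

**Partner bill.** The target peak already holds its idle adduct, and I take each idle adduct to hold a second partner. Maple at 30.0 min shows 40.0% as target plus idle adduct. This sum is the partner bill: turnovers of partner, in percent of the starting material charged.

**At your return.** Cedar reads 23% at 25.0 min, between maple's 18% at 20.0 min and 31% at 30.0 min, with less solid charged. So up to there I read target off the clock. For this flask, maple's bill is 50.0% of the solid reagent charged, so I expect maple's 31% at 30 min. I have no reading of saturation.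

**The forecast.** It says 54% and 20% of saturation, holding that “conversion scales with solid loading”. My reckoning differs on the first number.

**The result.** This flask gives 29.8% and 24.4% of saturation.

    starting material + initiating radical → capped initiator + first chain carrier (k = 1.54 × 10⁵ M⁻¹ s⁻¹)
    solid reagent ⇌ partner, rate k2*(cs2 - [partner]) while solid is left; crystals form when [partner] > cs2 (solubility = 8.10 mM, k = 4.79 × 10⁻⁴ s⁻¹)
    partner + first chain carrier → target + second chain carrier (k = 16900 M⁻¹ s⁻¹)
    2 starting material → self-condensation product (k = 0.0238 M⁻¹ s⁻¹)
    2 first chain carrier → ended chains (k = 2.00 × 10⁶ M⁻¹ s⁻¹)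
    partner + target ⇌ idle adduct, settled at all times (K = 173 M⁻¹)
    starting material + second chain carrier → by-product + first chain carrier (k = 5760 M⁻¹ s⁻¹)
    initiator → 2 initiating radical (k = 1.81 × 10⁻⁵ s⁻¹)

**Not at rest.** At 30 min this flask's bill is 37.4%, with 33% of the starting material still there. At 300 min this flask's target stands at 60.0% and its bill at 69.4%, with starting material at 0%.

**Smaller charge.** In a neighbour with 0.320 equiv of solid reagent, maple's bill is 125% of that neighbour's charge, so from maple's target share of the bill I estimate about 24.8%. That neighbour gives 22.6%.

(The numbers in the tables are simulated for an exercise, and the scatter is random.)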